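**Strategy.** The side-chain carbinol C2' (the acetoxy CH between C1'H2 and C3'H2) is treated as an aldehyde carbon. The C2'–C3' bond is made by catalyst-controlled addition of an undecylzinc reagent to a ring-bearing acetaldehyde, with acetylation in the same flask, so bond, stereocentre and ester arrive in one operation. The labile dienol ring is carried through this step as a ketal-protected 3-methoxycyclohexenone. Its C1 is a temporary stereocentre from a rhodium-catalysed vinylation. C1 then relays C6, C2 (a phenylselanyl mask for the C1=C2 alkene) and C3 by substrate control and is erased in the final selenoxide elimination.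

Key step: step 4

Remark: ring atoms are called C1 (bears the side chain), C2, C3 (carbinol), C4, C5 (C–OMe) and C6 (acetoxy carbon); side-chain atoms are C1', C2' (acetoxy carbon) and C3'. The sense of induction of the two catalytic steps is taken from the accepted models for these catalyst families; if either proved opposite, the ligand antipode would be used with no other change.

Step 1
Reactants: 1 3,4-dimethoxyphenol
Product: 2 3,4,4-trimethoxycyclohexa-2,5-dien-1-one
Conditions: PhI(OAc)2 (1.1 equiv), MeOH, 0 °C
Reagents that add atoms: methanol, CO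
Why: Oxidative dearomatisation of the para-methoxyphenol with PhI(OAc)2 gives a phenoxenium-type cation that methanol traps at the methoxy-bearing para carbon to give the para-quinone monoketal (a standard hypervalent-iodine phenol oxidation), and no stereocentre is formed.

Step 2
Reactants: 2 3,4,4-trimethoxycyclohexa-2,5-dien-1-one
Product: 3 (5R)-5-ethenyl-3,4,4-trimethoxycyclohex-2-en-1-one
Conditions: CH2=CHBF3K (2 equiv), [Rh(cod)2]BF4 (cod = 1,5-cyclooctadiene, 3 mol %), (R)-2,2'-bis(diphenylphosphino)-1,1'-binaphthyl (3.3 mol %), Et3N, toluene/H2O, 40 °C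
Reagents that add atoms: potassium vinyltrifluoroborate, C=C[B-](F)(F)F.[K+]
Why: Hayashi–Miyaura rhodium-catalysed asymmetric 1,4-addition, a reaction type precedented for quinone monoketals: the vinylrhodium species inserts only the unsubstituted enone C=C (the methoxy-bearing alkene is a deactivated vinylogous ester) and the (R)-bisphosphine sets the new stereocentre, ring C1, by catalyst control as (R).

Step 3
Reactants: 3 (5R)-5-ethenyl-3,4,4-trimethoxycyclohex-2-en-1-one
Product: 4 2-[(1S)-2,2,3-trimethoxy-5-oxocyclohex-3-en-1-yl]acetaldehyde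
Conditions: PdCl2(PhCN)2 (12 mol %), CuCl2·2H2O (12 mol %), AgNO2 (6 mol %), O2 (1 atm), t-BuOH/MeNO2 (15:1), rt
Reagents that add atoms: dioxygen, O=O
Why: Nitrite-modified, aldehyde-selective Wacker oxidation of the monosubstituted alkene, whose branched allylic carbon and neighbouring ketal oxygens both favour oxygen delivery to the terminal carbon; the C1 stereocentre is not enolisable here and is untouched.

Step 4
Reactants: 4 2-[(1S)-2,2,3-trimethoxy-5-oxocyclohex-3-en-1-yl]acetaldehyde; 5 1-iodoundecane
Product: 8 (2R)-1-[(1S)-2,2,3-trimethoxy-5-oxocyclohex-3-en-1-yl]tridecan-2-yl acetate, via diundecylzinc 6 (not isolated), via undecylzinc alkoxide 7 (not isolated)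
Conditions: 5 (4.4 equiv), Et2Zn (3 equiv), CuI (0.3 mol %), neat, 50 °C, then EtI and excess Et2Zn removed in vacuo; toluene, Ti(OiPr)4 (2 equiv), (1S,2S)-N,N'-bis(trifluoromethanesulfonyl)cyclohexane-1,2-diamine (8 mol %), −20 °C, then 4; then Ac2O (excess), 4-(dimethylamino)pyridine (cat.), 0 °C to rt
Reagents that add atoms: acetic anhydride, CC(=O)OC(C)=O
Why: Iodine–zinc exchange converts 5 into salt-free diundecylzinc 6, and within the chiral titanium bis(sulfonamide) complex one undecyl group is transferred to the aldehyde carbon of 4 (C2') to form the C2'–C3' bond, after which the alkoxide 7 is acetylated in the same flask. The closest known reaction type is the Yoshioka–Ohno–Knochel titanium/bis(sulfonamide)-catalysed enantioselective addition of dialkylzincs to aliphatic aldehydes. No ring is closed. The new stereocentre C2' (R) is set by the (1S,2S) ligand (catalyst control), since C2' has only CH2 groups as carbon neighbours and the existing stereocentre C1 is too remote to bias the carbonyl faces. The step needs chemoselectivity for the aldehyde over the ring ketone, the ketal and the enol ether, which the low electrophilicity of the vinylogous-ester carbonyl toward dialkylzincs and the mild Lewis acidity of Ti(OiPr)4 should secure, and it needs face selectivity at an α-unbranched aldehyde, for which this catalyst class is the established solution.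

Step 5
Reactants: 8 (2R)-1-[(1S)-2,2,3-trimethoxy-5-oxocyclohex-3-en-1-yl]tridecan-2-yl acetate
Product: 9 (2R)-1-[(1S)-3-methoxy-2,5-dioxocyclohex-3-en-1-yl]tridecan-2-yl acetate
Conditions: p-toluenesulfonic acid monohydrate (10 mol %), acetone/H2O (10:1), 0 °C to rt; NaHCO3 quench; used at once
Reagents that add atoms: water, O
Why: Acid-catalysed ketal hydrolysis; the resulting 2-methoxycyclohex-2-ene-1,4-dione belongs to an isolable class when kept cold and away from base, the vinylogous ester and the acetate should survive the brief treatment, and acid-catalysed enolisation at C1 (which would erode the stereocentre or aromatise the ring) is slow on this time scale.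

Step 6
Reactants: 9 (2R)-1-[(1S)-3-methoxy-2,5-dioxocyclohex-3-en-1-yl]tridecan-2-yl acetate
Product: 10 (2R)-1-[(1S,2S)-2-hydroxy-3-methoxy-5-oxocyclohex-3-en-1-yl]tridecan-2-yl acetate
Conditions: LiBH(s-Bu)3 (1.1 equiv), THF, −78 °C; H2O quench
Reagents that add atoms: none
Why: Chemo- and diastereoselective 1,2-reduction with a bulky trialkylborohydride: only the C6 carbonyl is electrophilic enough (C3 is a vinylogous-ester carbonyl and C4 is the electron-rich β-carbon of an enol ether, so conjugate reduction is disfavoured), and hydride should enter anti to the adjacent C1 substituent as in 2-alkylcyclohexanones, setting C6 (S) cis to the side chain by substrate control.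

Step 7
Reactants: 10 (2R)-1-[(1S,2S)-2-hydroxy-3-methoxy-5-oxocyclohex-3-en-1-yl]tridecan-2-yl acetate
Product: 12 (2R)-1-[(1R,2S,6S)-2-hydroxy-3-methoxy-5-oxo-6-(phenylselanyl)cyclohex-3-en-1-yl]tridecan-2-yl acetate, via dilithium alkoxide enolate 11 (not isolated)
Conditions: LiN(SiMe3)2 (2.2 equiv), THF, −78 °C; PhSeCl (1.2 equiv), −78 °C; aq. NaHCO3
Reagents that add atoms: benzeneselenenyl chloride, Cl[Se]c1ccccc1
Why: Reich–Sharpless α-selenenylation of a kinetic ketone enolate: the hydroxyl is first converted into its alkoxide (which also blocks γ-deprotonation), the vinylogous ester is deprotonated at C2, and PhSeCl should attack anti to the neighbouring C1 substituent, setting C2 with selenium trans to the side chain and therefore cis to C1–H as the later syn-elimination demands.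

Step 8
Reactants: 12 (2R)-1-[(1R,2S,6S)-2-hydroxy-3-methoxy-5-oxo-6-(phenylselanyl)cyclohex-3-en-1-yl]tridecan-2-yl acetate
Product: 13 (2R)-1-[(1R,2S,6S)-2-acetoxy-3-methoxy-5-oxo-6-(phenylselanyl)cyclohex-3-en-1-yl]tridecan-2-yl acetate
Conditions: Ac2O, pyridine, 4-(dimethylamino)pyridine (cat.), CH2Cl2, 0 °C to rt
Reagents that add atoms: acetic anhydride, CC(=O)OC(C)=O
Why: Pyridine/4-(dimethylamino)pyridine-catalysed O-acetylation of the secondary C6 alcohol, which creates no stereocentre and also levels any acetyl migration between the C2' and C6 oxygens that may have occurred in step 7.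

Step 9
Reactants: 13 (2R)-1-[(1R,2S,6S)-2-acetoxy-3-methoxy-5-oxo-6-(phenylselanyl)cyclohex-3-en-1-yl]tridecan-2-yl acetate
Product: 14 (2R)-1-[(1R,2S,5R,6S)-2-acetoxy-5-hydroxy-3-methoxy-6-(phenylselanyl)cyclohex-3-en-1-yl]tridecan-2-yl acetate
Conditions: LiBH(s-Bu)3 (1.3 equiv), THF, −78 to −40 °C; aq. NaHCO3 work-up without peroxide; chromatography on Et3N-deactivated silica
Reagents that add atoms: none
Why: 1,2-Reduction of the vinylogous-ester carbonyl (its β-carbon is fully substituted, so there is no conjugate path) by the bulky borohydride from the face opposite the adjacent phenylselanyl group, as known for α-seleno and α-thio cyclohexanones, should set C3–OH cis to selenium and hence trans to C6–OAc (substrate control relayed from C1 through C2), the acetates being inert at this temperature.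

Step 10
Reactants: 14 (2R)-1-[(1R,2S,5R,6S)-2-acetoxy-5-hydroxy-3-methoxy-6-(phenylselanyl)cyclohex-3-en-1-yl]tridecan-2-yl acetate
Product: 16 (2R)-1-[(3S,6S)-6-acetoxy-3-hydroxy-5-methoxycyclohexa-1,4-dien-1-yl]tridecan-2-yl acetate, via selenoxide 15 (not isolated)
Conditions: NaIO4 (2 equiv), NaHCO3, THF/MeOH/H2O, 0 °C to rt
Reagents that add atoms: none
Why: Selenide oxidation followed by selenoxide syn-elimination (Sharpless–Reich) at or below room temperature under buffered conditions: the only cis β-hydrogen is C1–H (C3–H is trans to selenium and elimination toward a carbinol carbon is disfavoured in any case), so the C1=C2 alkene should form regiospecifically, the temporary C1 and C2 stereocentres vanish and C3, C6 and C2' are untouched.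

**Compound list**

1 | 3,4-dimethoxyphenol | COc1ccc(O)cc1OC | starting material
2 | 3,4,4-trimethoxycyclohexa-2,5-dien-1-one | COC1=CC(=O)C=CC1(OC)OC | intermediate
3 | (5R)-5-ethenyl-3,4,4-trimethoxycyclohex-2-en-1-one | C=C[C@H]1CC(=O)C=C(OC)C1(OC)OC | intermediate
4 | 2-[(1S)-2,2,3-trimethoxy-5-oxocyclohex-3-en-1-yl]acetaldehyde | O=CC[C@H]1CC(=O)C=C(OC)C1(OC)OC | intermediate
5 | 1-iodoundecane | CCCCCCCCCCCI | starting material
6 | diundecylzinc | CCCCCCCCCCC[Zn]CCCCCCCCCCC | intermediate (not isolated)
7 | undecylzinc (2R)-1-[(1S)-2,2,3-trimethoxy-5-oxocyclohex-3-en-1-yl]tridecan-2-olate | CCCCCCCCCCC[C@H](C[C@H]1CC(=O)C=C(OC)C1(OC)OC)O[Zn]CCCCCCCCCCC | intermediate (not isolated)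
8 | (2R)-1-[(1S)-2,2,3-trimethoxy-5-oxocyclohex-3-en-1-yl]tridecan-2-yl acetate | CCCCCCCCCCC[C@H](C[C@H]1CC(=O)C=C(OC)C1(OC)OC)OC(C)=O | intermediate
9 | (2R)-1-[(1S)-3-methoxy-2,5-dioxocyclohex-3-en-1-yl]tridecan-2-yl acetate | CCCCCCCCCCC[C@H](C[C@H]1CC(=O)C=C(OC)C1=O)OC(C)=O | intermediate
10 | (2R)-1-[(1S,2S)-2-hydroxy-3-methoxy-5-oxocyclohex-3-en-1-yl]tridecan-2-yl acetate | CCCCCCCCCCC[C@H](C[C@H]1CC(=O)C=C(OC)[C@H]1O)OC(C)=O | intermediate
11 | dilithium alkoxide enolate of 10 | CCCCCCCCCCC[C@H](C[C@H]1C=C(O[Li])C=C(OC)[C@H]1O[Li])OC(C)=O | intermediate (not isolated)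
12 | (2R)-1-[(1R,2S,6S)-2-hydroxy-3-methoxy-5-oxo-6-(phenylselanyl)cyclohex-3-en-1-yl]tridecan-2-yl acetate | CCCCCCCCCCC[C@H](C[C@H]1[C@H]([Se]c2ccccc2)C(=O)C=C(OC)[C@H]1O)OC(C)=O | intermediate
13 | (2R)-1-[(1R,2S,6S)-2-acetoxy-3-methoxy-5-oxo-6-(phenylselanyl)cyclohex-3-en-1-yl]tridecan-2-yl acetate | CCCCCCCCCCC[C@H](C[C@H]1[C@H]([Se]c2ccccc2)C(=O)C=C(OC)[C@H]1OC(C)=O)OC(C)=O | intermediate
14 | (2R)-1-[(1R,2S,5R,6S)-2-acetoxy-5-hydroxy-3-methoxy-6-(phenylselanyl)cyclohex-3-en-1-yl]tridecan-2-yl acetate | CCCCCCCCCCC[C@H](C[C@H]1[C@H]([Se]c2ccccc2)[C@H](O)C=C(OC)[C@H]1OC(C)=O)OC(C)=O | intermediate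
15 | selenoxide of 14 | CCCCCCCCCCC[C@H](C[C@H]1[C@H]([Se](=O)c2ccccc2)[C@H](O)C=C(OC)[C@H]1OC(C)=O)OC(C)=O | intermediate (not isolated)
16 | (2R)-1-[(3S,6S)-6-acetoxy-3-hydroxy-5-methoxycyclohexa-1,4-dien-1-yl]tridecan-2-yl acetate | CCCCCCCCCCC[C@H](CC1=C[C@H](O)C=C(OC)[C@H]1OC(C)=O)OC(C)=O | target

**Totals.** Total step count: 10. Longest linear sequence: 10 steps (1 to 16); the commercial fragment 5 enters in step 4.

**Steps most likely to fail**

Step 9. What may go wrong: hydride delivery syn to selenium (poor facial selectivity, giving the C3 epimer and thus the cis ring diol pattern), or attack of the borohydride on the acetates. The fallback sets out from 13 and reduces the C3 carbonyl under reagent control instead. It uses a Corey–Bakshi–Shibata reduction with catecholborane and the antipode of 1-methyl-3,3-diphenyltetrahydro-1H,3H-pyrrolo[1,2-c][1,3,2]oxazaborole that reinforces delivery anti to selenium (toluene, −78 °C; esters are inert to catecholborane). It comes back to the route at 14 and makes no new compound (F0).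

Step 7. What may go wrong: competing deprotonation of the side-chain acetate by the amide base, or double selenenylation. The fallback sets out from 10 and removes the ester before any enolate chemistry. K2CO3 in MeOH at 0 °C should give the diol (4S,5S)-4-hydroxy-5-[(2R)-2-hydroxytridecyl]-3-methoxycyclohex-2-en-1-one F1. LiN(i-Pr)2 (3.3 equiv, THF, −78 °C) converts it into the trilithium dialkoxide enolate F2, which is not isolated, and PhSeCl then gives the seleno diol (4S,5R,6S)-4-hydroxy-5-[(2R)-2-hydroxytridecyl]-3-methoxy-6-(phenylselanyl)cyclohex-2-en-1-one F3. Ac2O, pyridine and 4-(dimethylamino)pyridine acetylate both hydroxyls at once, and the fallback comes back to the route at 13.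

Step 10. What may go wrong: slow elimination of the hydrogen-bonded β-hydroxy selenoxide, with competing re-addition of the selenenic acid to the enol ether and aromatisation of the product by loss of water or acetic acid. The fallback sets out from 14 and silylates the C3 hydroxyl first (Et3SiCl, imidazole, CH2Cl2) to give (2R)-1-[(1R,2S,5R,6S)-2-acetoxy-3-methoxy-6-(phenylselanyl)-5-(triethylsilyloxy)cyclohex-3-en-1-yl]tridecan-2-yl acetate F4. Oxidation with NaIO4/NaHCO3 gives its selenoxide F5, which is not isolated and should eliminate faster without the internal hydrogen bond to give (2R)-1-[(3S,6S)-6-acetoxy-5-methoxy-3-(triethylsilyloxy)cyclohexa-1,4-dien-1-yl]tridecan-2-yl acetate F6. Bu4NF buffered with AcOH (THF, 0 °C) then removes the silyl group and the fallback comes back to the route at 16.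

**Further compounds**

F0 | step 9 | none | none
F1 | step 7 | (4S,5S)-4-hydroxy-5-[(2R)-2-hydroxytridecyl]-3-methoxycyclohex-2-en-1-one | CCCCCCCCCCC[C@H](C[C@H]1CC(=O)C=C(OC)[C@H]1O)O
F2 | step 7 | trilithium dialkoxide enolate of F1 | CCCCCCCCCCC[C@H](C[C@H]1C=C(O[Li])C=C(OC)[C@H]1O[Li])O[Li]
F3 | step 7 | (4S,5R,6S)-4-hydroxy-5-[(2R)-2-hydroxytridecyl]-3-methoxy-6-(phenylselanyl)cyclohex-2-en-1-one | CCCCCCCCCCC[C@H](C[C@H]1[C@H]([Se]c2ccccc2)C(=O)C=C(OC)[C@H]1O)O
F4 | step 10 | (2R)-1-[(1R,2S,5R,6S)-2-acetoxy-3-methoxy-6-(phenylselanyl)-5-(triethylsilyloxy)cyclohex-3-en-1-yl]tridecan-2-yl acetate | CCCCCCCCCCC[C@H](C[C@H]1[C@H]([Se]c2ccccc2)[C@H](O[Si](CC)(CC)CC)C=C(OC)[C@H]1OC(C)=O)OC(C)=O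
F5 | step 10 | selenoxide of F4 | CCCCCCCCCCC[C@H](C[C@H]1[C@H]([Se](=O)c2ccccc2)[C@H](O[Si](CC)(CC)CC)C=C(OC)[C@H]1OC(C)=O)OC(C)=O
F6 | step 10 | (2R)-1-[(3S,6S)-6-acetoxy-5-methoxy-3-(triethylsilyloxy)cyclohexa-1,4-dien-1-yl]tridecan-2-yl acetate | CCCCCCCCCCC[C@H](CC1=C[C@H](O[Si](CC)(CC)CC)C=C(OC)[C@H]1OC(C)=O)OC(C)=O
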